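**Retrosynthetic overview**

1. Feature: the C3 ester oxygen and the C8 ketone are 1,6-related through C2–C1–C10–C9 (eremophilane numbering), a dissonant pattern. Cutting the C1–C10 bond of ring A gives the β-carbons of two enones, a vinyl ketone (C1–C3) and a cyclohexenone (C8–C10), to be joined reductively.
2. Target ⇒ furan: the Z-configured C8 ketone / C7=C11 / C12 carbinol unit is unveiled from a fused 3-methylfuran (temporary ring C) by singlet-oxygen opening and aldehyde reduction, after the trienoate (from (E)-non-3-en-2-one) is placed on O3.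
3. Furan ⇒ cis-fused 4,5-dimethyldecalin-3,8-dione: C3 is reduced to the 3α-alcohol while C8 is ketalised, C9 is hydroxylated through the Δ8(9) silyl enol ether, and C7 is annulated with 1-nitropropene.
4. Dione ⇒ bis-enone ⇒ (R)-3-methylcyclohex-2-enyl propanoate: SmI2 coupling closes ring A; an Ireland–Claisen rearrangement sets C4 and the quaternary C5, followed by allylic oxidation and vinyl addition.
5. Ring order: ring B is bought (3-methylcyclohex-2-en-1-one), ring A is closed in step 7, the furan ring C is built in step 15 and opened in step 20.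

Key step: step 7

Remark: eremophilane numbering is used for the bicyclic compounds (C3 carbinol, C4 CHMe, C5 CMe, C10 ring-fusion CH, C8 ketone, C9 carbinol, C11–C13 side chain) and β is the face of the C5 methyl. The target is assumed to be isolable as the open Z γ-hydroxy enone drawn, so the last steps are kept near neutral.

**Route**

Step 1
Reactants: 1 3-methylcyclohex-2-en-1-one
Product: 2 (R)-3-methylcyclohex-2-en-1-ol
Conditions: (S)-1-methyl-3,3-diphenyltetrahydro-1H,3H-pyrrolo[1,2-c][1,3,2]oxazaborole (10 mol %), catecholborane, toluene, −78 °C; aq. NaOH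
Reagents that add atoms: none
Why: Corey–Bakshi–Shibata reduction: the oxazaborolidine binds the carbonyl oxygen anti to the alkenyl arm, which acts as the large group, and hydride is delivered to one face to set C1 as (R); catecholborane at −78 °C should leave the trisubstituted alkene alone.

Step 2
Reactants: 2 (R)-3-methylcyclohex-2-en-1-ol; 3 propanoyl chloride
Product: 4 (R)-3-methylcyclohex-2-en-1-yl propanoate
Conditions: pyridine, 4-dimethylaminopyridine (cat.), CH2Cl2, 0 °C
Reagents that add atoms: propanoyl chloride (3), CCC(Cl)=O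
Why: Base-mediated acylation; the basic medium avoids ionisation of the allylic ester, so the carbinol centre should be kept.

Step 3
Reactants: 4 (R)-3-methylcyclohex-2-en-1-yl propanoate
Product: 7 (2R)-2-[(1S)-1-methylcyclohex-2-en-1-yl]propanoic acid, via silyl ketene acetal 5 (not isolated), via trimethylsilyl ester 6 (not isolated)
Conditions: LiN(iPr)2, THF, −78 °C; Me3SiCl, Et3N, −78 °C → reflux; 1 M HCl
Reagents that add atoms: none
Why: Ireland–Claisen rearrangement: LiN(iPr)2 in THF gives the (E)-silyl ketene acetal 5, which should rearrange suprafacially through a chair-like transition state, forming the C4–C5 bond on the ring face that the C–O bond leaves (C5 becomes S) with the ketene acetal methyl turned away from the ring (C4 becomes R); the boat-like path of any (Z)-acetal leads to the same diastereomer.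

Step 4
Reactants: 7 (2R)-2-[(1S)-1-methylcyclohex-2-en-1-yl]propanoic acid
Product: 9 (2R)-N-methoxy-N-methyl-2-[(1S)-1-methylcyclohex-2-en-1-yl]propanamide, via acid chloride 8 (not isolated)
Conditions: (COCl)2, N,N-dimethylformamide (cat.), CH2Cl2, 0 °C → rt; then MeNHOMe·HCl, pyridine, 0 °C
Reagents that add atoms: N,O-dimethylhydroxylamine hydrochloride, CNOC.Cl
Why: Acid chloride formation and amidation (Weinreb amide synthesis); with pyridine as the only base no ketene should form, so C4 keeps its configuration.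

Step 5
Reactants: 9 (2R)-N-methoxy-N-methyl-2-[(1S)-1-methylcyclohex-2-en-1-yl]propanamide
Product: 10 (2R)-N-methoxy-N-methyl-2-[(1S)-1-methyl-4-oxocyclohex-2-en-1-yl]propanamide
Conditions: CrO3, 3,5-dimethylpyrazole, CH2Cl2, −20 °C
Reagents that add atoms: chromium trioxide, O=[Cr](=O)=O
Why: Allylic oxidation with the CrO3–3,5-dimethylpyrazole complex: C8 is the only allylic methylene because C5 is quaternary, and the amide is inert to the oxidant.

Step 6
Reactants: 10 (2R)-N-methoxy-N-methyl-2-[(1S)-1-methyl-4-oxocyclohex-2-en-1-yl]propanamide; 11 vinylmagnesium bromide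
Product: 14 (4S)-4-methyl-4-[(2R)-3-oxopent-4-en-2-yl]cyclohex-2-en-1-one, via silyl dienol ether 12 (not isolated), via magnesium hemiaminal 13 (not isolated)
Conditions: LiN(iPr)2, Me3SiCl, THF, −78 °C; vinylmagnesium bromide, −78 → 0 °C; cold 1 M HCl
Reagents that add atoms: vinylmagnesium bromide (11), C=C[Mg]Br
Why: Weinreb ketone synthesis with in-flask masking: kinetic deprotonation at C7 and silylation turn the ring enone into the cross-conjugated silyl dienol ether 12, which is inert to the Grignard reagent, the chelated adduct 13 stops at mono-addition, and the cold acid quench frees both carbonyls while protonating the released N,O-dimethylhydroxylamine so that it cannot add to the vinyl ketone.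

Step 7
Reactants: 14 (4S)-4-methyl-4-[(2R)-3-oxopent-4-en-2-yl]cyclohex-2-en-1-one
Product: 15 cis-fused (4R,5S,10R)-4,5-dimethyldecalin-3,8-dione
Conditions: SmI2 (2.2 equiv), HMPA, t-BuOH, THF, −78 °C; aq. NH4Cl
Reagents that add atoms: none
Why: Single-electron transfer from SmI2–HMPA to either enone (the unhindered vinyl ketone first) gives a samarium-bound radical anion with spin on its β-carbon; this adds to the β-carbon of the partner enone to form C1–C10, the resulting C9 α-keto radical takes a second electron, and the bis(samarium enolate) is protonated at C2 and C9 by t-BuOH and on work-up. The closest known reaction type is the SmI2-promoted (or cathodic) intramolecular hydrodimerisation of tethered bis-enones. Ring A closes 6-exo-trig (C1 onto C10 of the C9=C10 bond, through C2–C3–C4–C5). The new centre C10 is controlled by the quaternary C5: the tether can reach C10 only on the face it occupies and attacks axially through a chair in which the C4 methyl is equatorial, so H10 ends cis to the C5 methyl (cis fusion), while C4 is untouched because the enolate formed at C3 lies toward C2. The step needs β,β-coupling to beat pinacol coupling, simple 1,4-reduction of either enone and reduction of the product ketones; both acceptors are enones whose radical anions carry spin at the β-carbon, the geminal substitution at C5 favours closure, and the product stays masked as its bis-enolate until the quench at −78 °C.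

Step 8
Reactants: 15 cis-fused (4R,5S,10R)-4,5-dimethyldecalin-3,8-dione
Product: 16 8,8-ethylenedioxy-4β,5β-dimethyl-10βH-decalin-3-one
Conditions: (Me3SiOCH2)2, Me3SiOTf (cat.), CH2Cl2, −78 °C; pyridine quench
Reagents that add atoms: 1,2-bis(trimethylsilyloxy)ethane, C[Si](C)(C)OCCO[Si](C)(C)C
Why: Silyl triflate-catalysed ketalisation: the C8 carbonyl between two methylenes reacts, the C3 carbonyl between the C4 methine and quaternary C5 does not, and the aprotic −78 °C conditions should not enolise C3 toward the epimerisable C4.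

Step 9
Reactants: 16 8,8-ethylenedioxy-4β,5β-dimethyl-10βH-decalin-3-one
Product: 17 8,8-ethylenedioxy-4β,5β-dimethyl-10βH-decalin-3α-ol
Conditions: Li, NH3 (l), THF, EtOH, −78 °C; NH4Cl
Reagents that add atoms: none
Why: Dissolving-metal reduction of a ketone: the carbinyl anion is protonated under thermodynamic control to place the C3 hydroxyl equatorial and trans to the equatorial C4 methyl (3α), whereas hydride reagents, whose axial approach is blocked by the syn-axial C5 substituent, would favour the 3β epimer.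

Step 10
Reactants: 17 8,8-ethylenedioxy-4β,5β-dimethyl-10βH-decalin-3α-ol
Product: 18 8,8-ethylenedioxy-4β,5β-dimethyl-10βH-decalin-3α-yl pivalate
Conditions: t-BuCOCl, 4-dimethylaminopyridine, pyridine, 50 °C
Reagents that add atoms: pivaloyl chloride, CC(C)(C)C(Cl)=O
Why: Catalysed acylation; the pivalate is chosen because it resists LiN(iPr)2 and the later mild acid steps and can be cut reductively once C8 is locked in the furan.

Step 11
Reactants: 18 8,8-ethylenedioxy-4β,5β-dimethyl-10βH-decalin-3α-yl pivalate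
Product: 19 4β,5β-dimethyl-8-oxo-10βH-decalin-3α-yl pivalate
Conditions: pyridinium p-toluenesulfonate, acetone/H2O, 55 °C
Reagents that add atoms: water, O
Why: Acid-catalysed ketal hydrolysis; C4 is no longer α to a carbonyl, so no stereocentre is at risk, and the pivalate is stable.

Step 12
Reactants: 19 4β,5β-dimethyl-8-oxo-10βH-decalin-3α-yl pivalate
Product: 20 4β,5β-dimethyl-8-(triethylsilyloxy)-10βH-decal-8(9)-en-3α-yl pivalate
Conditions: Et3SiOTf, Et3N, CH2Cl2, 0 °C → rt
Reagents that add atoms: triethylsilyl trifluoromethanesulfonate, CC[Si](CC)(CC)OS(=O)(=O)C(F)(F)F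
Why: Silyl enol ether formation under equilibrating (soft enolisation) conditions: in the cis-fused ring system the C8 ketone should enolise toward C9 and the ring fusion, as cis-fused 3-keto steroids do toward C4, so the Δ8(9) ether should dominate.

Step 13
Reactants: 20 4β,5β-dimethyl-8-(triethylsilyloxy)-10βH-decal-8(9)-en-3α-yl pivalate
Product: 22 4β,5β-dimethyl-8-oxo-9β-(triethylsilyloxy)-10βH-decalin-3α-yl pivalate, via silyloxy epoxide 21 (not isolated)
Conditions: mCPBA, NaHCO3, CH2Cl2, −20 °C → rt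
Reagents that add atoms: 3-chloroperoxybenzoic acid, OOC(=O)c1cccc(Cl)c1
Why: Rubottom oxidation: the peracid should epoxidise the enol ether from the β face, the α face being screened by the axial C5–C4 bond of ring A, and the silyloxy epoxide 21 opens with 1,4-silyl shift to the equatorial 9β-silyloxy ketone, which is also the more stable C9 epimer.

Step 14
Reactants: 23 1-nitropropan-2-ol
Product: 25 (E)-1-nitroprop-1-ene, via mesylate 24 (not isolated)
Conditions: MsCl, Et3N, CH2Cl2, 0 °C
Reagents that add atoms: none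
Why: Mesylation and base-induced elimination (dehydration of a Henry-type adduct) give the conjugated (E)-nitroalkene, which is used fresh.

Step 15
Reactants: 22 4β,5β-dimethyl-8-oxo-9β-(triethylsilyloxy)-10βH-decalin-3α-yl pivalate; 25 (E)-1-nitroprop-1-ene
Product: 28 9β-(triethylsilyloxy)-10βH-furanoeremophilan-3α-yl pivalate, via lithium nitronate 26 (not isolated), via keto aldehyde 27 (not isolated)
Conditions: LiN(iPr)2, THF, −78 °C; 25, −78 °C; aq. TiCl3, NH4OAc, 0 °C → rt; then pyridinium p-toluenesulfonate, toluene, 50 °C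
Reagents that add atoms: (E)-1-nitroprop-1-ene (25), C/C=C/[N+](=O)[O-]
Why: Michael addition, Nef reaction and Paal–Knorr closure in sequence: LiN(iPr)2 removes a C7 proton (the methylene, not the silyloxy-bearing C9), the enolate adds to the methyl-bearing carbon of 25 so that the methyl ends on C11, buffered aqueous TiCl3 (reductive Nef reaction) turns the nitronate 26 into the aldehyde 27, and mild acid closes and aromatises the 3-methylfuran, which erases the C7 and C11 centres.

Step 16
Reactants: 28 9β-(triethylsilyloxy)-10βH-furanoeremophilan-3α-yl pivalate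
Product: 29 9β-(triethylsilyloxy)-10βH-furanoeremophilan-3α-ol
Conditions: LiAlH4, Et2O, 0 °C
Reagents that add atoms: none
Why: Reductive ester cleavage; the molecule has no other carbonyl at this stage, and the furan and the silyl ether are inert to LiAlH4.

Step 17
Reactants: 30 (E)-non-3-en-2-one; 31 triethyl 4-phosphonocrotonate
Product: 32 ethyl (2E,4E,6E)-5-methyldodeca-2,4,6-trienoate
Conditions: LiN(SiMe3)2, THF, −78 → 0 °C
Reagents that add atoms: triethyl 4-phosphonocrotonate (31), CCOC(=O)/C=C/CP(=O)(OCC)OCC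
Why: Vinylogous Horner–Wadsworth–Emmons olefination: the stabilised phosphonate anion keeps the 2E bond and should form the new C4=C5 bond mainly E; the minor 4Z isomer is removed by chromatography or equilibrated with a trace of iodine.

Step 18
Reactants: 32 ethyl (2E,4E,6E)-5-methyldodeca-2,4,6-trienoate
Product: 33 (2E,4E,6E)-5-methyldodeca-2,4,6-trienoic acid
Conditions: LiOH, THF/MeOH/H2O, rt; then 1 M HCl to pH 3
Reagents that add atoms: lithium hydroxide, [Li+].[OH-]
Why: Ester saponification; the conjugated triene is stable to LiOH at room temperature.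

Step 19
Reactants: 29 9β-(triethylsilyloxy)-10βH-furanoeremophilan-3α-ol; 33 (2E,4E,6E)-5-methyldodeca-2,4,6-trienoic acid
Product: 35 9β-(triethylsilyloxy)-10βH-furanoeremophilan-3α-yl (2E,4E,6E)-5-methyldodeca-2,4,6-trienoate, via mixed anhydride 34 (not isolated)
Conditions: 2,4,6-trichlorobenzoyl chloride, Et3N, THF, rt; then 29, 4-dimethylaminopyridine, toluene, rt → 40 °C
Reagents that add atoms: (2E,4E,6E)-5-methyldodeca-2,4,6-trienoic acid (33), CCCCC/C=C/C(C)=C/C=C/C(=O)O
Why: Yamaguchi esterification: the mixed anhydride 34 acylates the hindered equatorial 3α-hydroxyl under nucleophilic catalysis with retention at C3, and nothing else in 29 is nucleophilic.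

Step 20
Reactants: 35 9β-(triethylsilyloxy)-10βH-furanoeremophilan-3α-yl (2E,4E,6E)-5-methyldodeca-2,4,6-trienoate
Product: 37 (7(11)Z)-8,12-dioxo-9β-(triethylsilyloxy)-10βH-eremophil-7(11)-en-3α-yl (2E,4E,6E)-5-methyldodeca-2,4,6-trienoate, via furan endoperoxide 36 (not isolated)
Conditions: O2, methylene blue (methylthioninium chloride, cat.), red light, CH2Cl2, −78 °C; then Me2S, −78 → 0 °C
Reagents that add atoms: oxygen, O=O
Why: [4+2] Cycloaddition of singlet oxygen to the furan and reduction of the endoperoxide 36 by Me2S give the 1,4-dicarbonyl with the Z geometry fixed by the former ring; the trialkylfuran should react far faster than the electron-poor trienoate, and a low-triplet-energy sensitiser with red light at −78 °C should not isomerise the triene.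

Step 21
Reactants: 37 (7(11)Z)-8,12-dioxo-9β-(triethylsilyloxy)-10βH-eremophil-7(11)-en-3α-yl (2E,4E,6E)-5-methyldodeca-2,4,6-trienoate
Product: 38 (7(11)Z)-12-hydroxy-8-oxo-9β-(triethylsilyloxy)-10βH-eremophil-7(11)-en-3α-yl (2E,4E,6E)-5-methyldodeca-2,4,6-trienoate
Conditions: NaBH4, EtOH/CH2Cl2, −78 °C; pH 7 buffer
Reagents that add atoms: none
Why: Chemoselective 1,2-reduction by NaBH4: the aldehyde should react at −78 °C while the C8 ketone, flanked by the tetrasubstituted alkene and the silyloxy-bearing C9, does not, and conjugate reduction is disfavoured because both alkene carbons are fully substituted.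

Step 22
Reactants: 38 (7(11)Z)-12-hydroxy-8-oxo-9β-(triethylsilyloxy)-10βH-eremophil-7(11)-en-3α-yl (2E,4E,6E)-5-methyldodeca-2,4,6-trienoate
Product: 39 (7(11)Z)-9β,12-dihydroxy-8-oxo-10βH-eremophil-7(11)-en-3α-yl (2E,4E,6E)-5-methyldodeca-2,4,6-trienoate (target, 3R,4R,5R,9R,10S)
Conditions: Bu4NF, AcOH (1:1), THF, 0 °C
Reagents that add atoms: none
Why: Fluoride desilylation buffered with acetic acid: the α-keto silyl ether is cleaved near neutrality, which avoids acid-induced closure of the Z γ-hydroxy enone back to the furan and base-induced epimerisation or ketol shift at C9.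

**Compound list**

1 | 3-methylcyclohex-2-en-1-one | CC1=CC(=O)CCC1 | starting material
2 | (R)-3-methylcyclohex-2-en-1-ol | O[C@H]1C=C(C)CCC1 | intermediate
3 | propanoyl chloride | CCC(Cl)=O | starting material
4 | (R)-3-methylcyclohex-2-en-1-yl propanoate | CCC(=O)O[C@H]1C=C(C)CCC1 | intermediate
5 | (E)-1-{[(1R)-3-methylcyclohex-2-en-1-yl]oxy}-1-(trimethylsilyloxy)prop-1-ene (not isolated) | C/C=C(/O[Si](C)(C)C)O[C@H]1C=C(C)CCC1 | intermediate
6 | trimethylsilyl (2R)-2-[(1S)-1-methylcyclohex-2-en-1-yl]propanoate (not isolated) | C[Si](C)(C)OC(=O)[C@H](C)[C@]1(C)C=CCCC1 | intermediate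
7 | (2R)-2-[(1S)-1-methylcyclohex-2-en-1-yl]propanoic acid | OC(=O)[C@H](C)[C@]1(C)C=CCCC1 | intermediate
8 | (2R)-2-[(1S)-1-methylcyclohex-2-en-1-yl]propanoyl chloride (not isolated) | ClC(=O)[C@H](C)[C@]1(C)C=CCCC1 | intermediate
9 | (2R)-N-methoxy-N-methyl-2-[(1S)-1-methylcyclohex-2-en-1-yl]propanamide | CON(C)C(=O)[C@H](C)[C@]1(C)C=CCCC1 | intermediate
10 | (2R)-N-methoxy-N-methyl-2-[(1S)-1-methyl-4-oxocyclohex-2-en-1-yl]propanamide | CON(C)C(=O)[C@H](C)[C@]1(C)C=CC(=O)CC1 | intermediate
11 | vinylmagnesium bromide | C=C[Mg]Br | starting material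
12 | (2R)-N-methoxy-N-methyl-2-[(1S)-1-methyl-4-(trimethylsilyloxy)cyclohexa-2,4-dien-1-yl]propanamide (not isolated) | CON(C)C(=O)[C@H](C)[C@]1(C)C=CC(O[Si](C)(C)C)=CC1 | intermediate
13 | bromomagnesium alkoxide of the tetrahedral vinyl adduct of 12 (not isolated) | C=CC(O[Mg]Br)(N(C)OC)[C@H](C)[C@]1(C)C=CC(O[Si](C)(C)C)=CC1 | intermediate
14 | (4S)-4-methyl-4-[(2R)-3-oxopent-4-en-2-yl]cyclohex-2-en-1-one | C=CC(=O)[C@H](C)[C@]1(C)C=CC(=O)CC1 | intermediate
15 | cis-fused (4R,5S,10R)-4,5-dimethyldecalin-3,8-dione (4β,5β-dimethyl, 10βH) | O=C1CC[C@@H]2CC(=O)CC[C@]2(C)[C@H]1C | intermediate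
16 | 8,8-ethylenedioxy-4β,5β-dimethyl-10βH-decalin-3-one | O=C1CC[C@@H]2CC3(OCCO3)CC[C@]2(C)[C@H]1C | intermediate
17 | 8,8-ethylenedioxy-4β,5β-dimethyl-10βH-decalin-3α-ol | O[C@@H]1CC[C@@H]2CC3(OCCO3)CC[C@]2(C)[C@H]1C | intermediate
18 | 8,8-ethylenedioxy-4β,5β-dimethyl-10βH-decalin-3α-yl pivalate | CC(C)(C)C(=O)O[C@@H]1CC[C@@H]2CC3(OCCO3)CC[C@]2(C)[C@H]1C | intermediate
19 | 4β,5β-dimethyl-8-oxo-10βH-decalin-3α-yl pivalate | CC(C)(C)C(=O)O[C@@H]1CC[C@@H]2CC(=O)CC[C@]2(C)[C@H]1C | intermediate
20 | 4β,5β-dimethyl-8-(triethylsilyloxy)-10βH-decal-8(9)-en-3α-yl pivalate | CC(C)(C)C(=O)O[C@@H]1CC[C@@H]2C=C(O[Si](CC)(CC)CC)CC[C@]2(C)[C@H]1C | intermediate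
21 | 8β,9β-epoxy-4β,5β-dimethyl-8α-(triethylsilyloxy)-10βH-decalin-3α-yl pivalate (not isolated) | CC(C)(C)C(=O)O[C@@H]1CC[C@@H]2[C@H]3O[C@@]3(O[Si](CC)(CC)CC)CC[C@]2(C)[C@H]1C | intermediate
22 | 4β,5β-dimethyl-8-oxo-9β-(triethylsilyloxy)-10βH-decalin-3α-yl pivalate | CC(C)(C)C(=O)O[C@@H]1CC[C@@H]2[C@@H](O[Si](CC)(CC)CC)C(=O)CC[C@]2(C)[C@H]1C | intermediate
23 | 1-nitropropan-2-ol | CC(O)C[N+](=O)[O-] | starting material
24 | 1-nitropropan-2-yl methanesulfonate (not isolated) | CC(OS(C)(=O)=O)C[N+](=O)[O-] | intermediate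
25 | (E)-1-nitroprop-1-ene | C/C=C/[N+](=O)[O-] | intermediate
26 | lithium nitronate of the 7-(1-nitropropan-2-yl) derivative of 22, epimer mixture at C7 and C11 (not isolated) | CC(C)(C)C(=O)O[C@@H]1CC[C@@H]2[C@@H](O[Si](CC)(CC)CC)C(=O)C(C(C)C=[N+]([O-])[O-])C[C@]2(C)[C@H]1C.[Li+] | intermediate
27 | 7-(1-oxopropan-2-yl) derivative of 22, epimer mixture at C7 and C11 (not isolated) | CC(C)(C)C(=O)O[C@@H]1CC[C@@H]2[C@@H](O[Si](CC)(CC)CC)C(=O)C(C(C)C=O)C[C@]2(C)[C@H]1C | intermediate
28 | 9β-(triethylsilyloxy)-10βH-furanoeremophilan-3α-yl pivalate | CC(C)(C)C(=O)O[C@@H]1CC[C@@H]2[C@@H](O[Si](CC)(CC)CC)c3occ(C)c3C[C@]2(C)[C@H]1C | intermediate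
29 | 9β-(triethylsilyloxy)-10βH-furanoeremophilan-3α-ol | O[C@@H]1CC[C@@H]2[C@@H](O[Si](CC)(CC)CC)c3occ(C)c3C[C@]2(C)[C@H]1C | intermediate
30 | (E)-non-3-en-2-one | CCCCC/C=C/C(C)=O | starting material
31 | triethyl 4-phosphonocrotonate | CCOC(=O)/C=C/CP(=O)(OCC)OCC | starting material
32 | ethyl (2E,4E,6E)-5-methyldodeca-2,4,6-trienoate | CCCCC/C=C/C(C)=C/C=C/C(=O)OCC | intermediate
33 | (2E,4E,6E)-5-methyldodeca-2,4,6-trienoic acid | CCCCC/C=C/C(C)=C/C=C/C(=O)O | intermediate
34 | (2E,4E,6E)-5-methyldodeca-2,4,6-trienoic 2,4,6-trichlorobenzoic anhydride (not isolated) | CCCCC/C=C/C(C)=C/C=C/C(=O)OC(=O)c1c(Cl)cc(Cl)cc1Cl | intermediate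
35 | 9β-(triethylsilyloxy)-10βH-furanoeremophilan-3α-yl (2E,4E,6E)-5-methyldodeca-2,4,6-trienoate | CCCCC/C=C/C(C)=C/C=C/C(=O)O[C@@H]1CC[C@@H]2[C@@H](O[Si](CC)(CC)CC)c3occ(C)c3C[C@]2(C)[C@H]1C | intermediate
36 | 8,12-epidioxide (furan endoperoxide) of 35 (not isolated) | CCCCC/C=C/C(C)=C/C=C/C(=O)O[C@@H]1CC[C@@H]2[C@@H](O[Si](CC)(CC)CC)C34OOC(O3)C(C)=C4C[C@]2(C)[C@H]1C | intermediate
37 | (7(11)Z)-8,12-dioxo-9β-(triethylsilyloxy)-10βH-eremophil-7(11)-en-3α-yl (2E,4E,6E)-5-methyldodeca-2,4,6-trienoate | CCCCC/C=C/C(C)=C/C=C/C(=O)O[C@@H]1CC[C@@H]2[C@@H](O[Si](CC)(CC)CC)C(=O)/C(=C(/C)C=O)C[C@]2(C)[C@H]1C | intermediate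
38 | (7(11)Z)-12-hydroxy-8-oxo-9β-(triethylsilyloxy)-10βH-eremophil-7(11)-en-3α-yl (2E,4E,6E)-5-methyldodeca-2,4,6-trienoate | CCCCC/C=C/C(C)=C/C=C/C(=O)O[C@@H]1CC[C@@H]2[C@@H](O[Si](CC)(CC)CC)C(=O)/C(=C(/C)CO)C[C@]2(C)[C@H]1C | intermediate
39 | (7(11)Z)-9β,12-dihydroxy-8-oxo-10βH-eremophil-7(11)-en-3α-yl (2E,4E,6E)-5-methyldodeca-2,4,6-trienoate, (3R,4R,5R,9R,10S) | CCCCC/C=C/C(C)=C/C=C/C(=O)O[C@@H]1CC[C@@H]2[C@@H](O)C(=O)/C(=C(/C)CO)C[C@]2(C)[C@H]1C | target

**Step count and risks**

Total step count: 22. Longest linear sequence: 19 steps (steps 1–13, 15, 16, 19–22); steps 14 and 17–18 are side branches.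

Steps most likely to fail:

1. Step 7 (key step). After the first electron transfer the radical anion may take a second electron and a proton faster than it cyclises, giving the ethyl ketone or the saturated ring ketone. The two ketyls may also couple head to head, or the freed ketones may be reduced further. The fallback sets out from 14 and comes back at 15; it makes the same C1–C10 bond by a tin-hydride chain instead of electron transfer. HBr (from Me3SiBr and methanol, CH2Cl2, −20 °C) is added across the vinyl ketone to give (4S)-4-[(2R)-5-bromo-3-oxopentan-2-yl]-4-methylcyclohex-2-en-1-one F1. Slow addition of Bu3SnH with azobisisobutyronitrile in benzene at 80 °C then generates the primary C1 radical, which should add 6-exo-trig to C10 of the enone (Giese-type addition) from the same face, and hydrogen transfer to C9 gives 15.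

2. Step 3. Incomplete control of ketene acetal geometry, or competition between chair-like and boat-like transition states, would give the C4 epimer beside 7. The fallback sets out from 2 and comes back at 9; only C5 is set by rearrangement and C4 is set by an auxiliary. Acetylation of 2 (Ac2O, pyridine) gives (R)-3-methylcyclohex-2-en-1-yl acetate F2. Ireland–Claisen rearrangement (LiN(iPr)2, Me3SiCl, THF, −78 °C → reflux, acid work-up) gives (R)-2-(1-methylcyclohex-2-en-1-yl)acetic acid F3. Coupling with (R)-4-benzyloxazolidin-2-one (dicyclohexylcarbodiimide, 4-dimethylaminopyridine) gives (4R)-4-benzyl-3-{2-[(1R)-1-methylcyclohex-2-en-1-yl]acetyl}-1,3-oxazolidin-2-one F4. Evans alkylation (NaN(SiMe3)2, then MeI, −78 °C) methylates the Z-enolate on the face away from the benzyl group to give (4R)-4-benzyl-3-{(2R)-2-[(1S)-1-methylcyclohex-2-en-1-yl]propanoyl}-1,3-oxazolidin-2-one F5. AlMe3 with MeNHOMe·HCl then exchanges the auxiliary for the N-methoxy-N-methylamide 9.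

3. Step 20. The trienoate may be attacked by singlet oxygen or isomerised by the sensitiser before the furan is consumed. The fallback sets out from 29 and comes back at 39; the furan is opened before the triene is introduced. Photooxygenation of 29 itself under the same conditions, with Me2S reduction, gives 3α-hydroxy-8,12-dioxo-9β-(triethylsilyloxy)-10βH-eremophil-7(11)Z-ene F6. NaBH4 at −78 °C gives 3α,12-dihydroxy-9β-(triethylsilyloxy)-10βH-eremophil-7(11)Z-en-8-one F7. t-BuMe2SiCl with imidazole at 0 °C should silylate only the primary allylic hydroxyl, giving 12-(tert-butyldimethylsilyloxy)-3α-hydroxy-9β-(triethylsilyloxy)-10βH-eremophil-7(11)Z-en-8-one F8. Yamaguchi esterification of the hindered O3 with 33 gives 12-(tert-butyldimethylsilyloxy)-8-oxo-9β-(triethylsilyloxy)-10βH-eremophil-7(11)Z-en-3α-yl (2E,4E,6E)-5-methyldodeca-2,4,6-trienoate F9. Bu4NF buffered with AcOH removes both silyl groups to give 39.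

**Further compounds**

F1 | step 7 | (4S)-4-[(2R)-5-bromo-3-oxopentan-2-yl]-4-methylcyclohex-2-en-1-one | BrCCC(=O)[C@H](C)[C@]1(C)C=CC(=O)CC1
F2 | step 3 | (R)-3-methylcyclohex-2-en-1-yl acetate | CC(=O)O[C@H]1C=C(C)CCC1
F3 | step 3 | (R)-2-(1-methylcyclohex-2-en-1-yl)acetic acid | OC(=O)C[C@]1(C)C=CCCC1
F4 | step 3 | (4R)-4-benzyl-3-{2-[(1R)-1-methylcyclohex-2-en-1-yl]acetyl}-1,3-oxazolidin-2-one | O=C(C[C@]1(C)C=CCCC1)N1[C@H](Cc2ccccc2)COC1=O
F5 | step 3 | (4R)-4-benzyl-3-{(2R)-2-[(1S)-1-methylcyclohex-2-en-1-yl]propanoyl}-1,3-oxazolidin-2-one | O=C(N1[C@H](Cc2ccccc2)COC1=O)[C@H](C)[C@]1(C)C=CCCC1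
F6 | step 20 | 3α-hydroxy-8,12-dioxo-9β-(triethylsilyloxy)-10βH-eremophil-7(11)Z-ene | O[C@@H]1CC[C@@H]2[C@@H](O[Si](CC)(CC)CC)C(=O)/C(=C(/C)C=O)C[C@]2(C)[C@H]1C
F7 | step 20 | 3α,12-dihydroxy-9β-(triethylsilyloxy)-10βH-eremophil-7(11)Z-en-8-one | O[C@@H]1CC[C@@H]2[C@@H](O[Si](CC)(CC)CC)C(=O)/C(=C(/C)CO)C[C@]2(C)[C@H]1C
F8 | step 20 | 12-(tert-butyldimethylsilyloxy)-3α-hydroxy-9β-(triethylsilyloxy)-10βH-eremophil-7(11)Z-en-8-one | O[C@@H]1CC[C@@H]2[C@@H](O[Si](CC)(CC)CC)C(=O)/C(=C(/C)CO[Si](C)(C)C(C)(C)C)C[C@]2(C)[C@H]1C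
F9 | step 20 | 12-(tert-butyldimethylsilyloxy)-8-oxo-9β-(triethylsilyloxy)-10βH-eremophil-7(11)Z-en-3α-yl (2E,4E,6E)-5-methyldodeca-2,4,6-trienoate | CCCCC/C=C/C(C)=C/C=C/C(=O)O[C@@H]1CC[C@@H]2[C@@H](O[Si](CC)(CC)CC)C(=O)/C(=C(/C)CO[Si](C)(C)C(C)(C)C)C[C@]2(C)[C@H]1C
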